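The plan cuts the oxazole ring at C4–C5 and O1–C2. Oxazole C5, the atom bonded to indole C3, has the oxidation level of an aldehyde carbon and already carries O1. The missing C4–N3–C2 unit can therefore come from tosylmethyl isocyanide. One van Leusen operation converts a 3-formylindole into the complete 5-(indol-3-yl)oxazole and leaves C2–H and C4–H open for halogenation. The precursor is 6-bromo-4-methoxyindole-3-carbaldehyde with a tosyl group on N1, which removes the vinylogous-amide deactivation of the formyl group. Double iodination, a C2-selective Suzuki coupling with a Boc-pyrrolylboronic acid, and one acid-free global deprotection complete the target.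

Key step: step 3

Assumption: the target has no stereocentre. The only stereocentres on the route are the two transient ones of oxazoline 6 (racemic, trans, one enantiomer drawn), and both disappear on aromatisation.

Step 1
Reactants: 1 6-bromo-4-methoxy-1H-indole
Product: 3 6-bromo-4-methoxy-1H-indole-3-carbaldehyde, via iminium chloride 2 (not isolated)
Conditions: POCl3 (1.2 equiv), DMF, 0 → 40 °C; then aq NaOH, 0 °C → rt
Reagents that add atoms: N,N-dimethylformamide CN(C)C=O; water O
Why: Vilsmeier–Haack formylation, in which the chloroiminium ion made from POCl3 and DMF attacks indole C3, the enamine β-carbon and the most nucleophilic site (benzenoid C5 and C7 are damped by the 6-bromine), and alkaline hydrolysis of 2 releases the aldehyde.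

Step 2
Reactants: 3 6-bromo-4-methoxy-1H-indole-3-carbaldehyde
Product: 4 6-bromo-4-methoxy-1-tosyl-1H-indole-3-carbaldehyde
Conditions: NaH (1.2 equiv), THF, 0 °C; TsCl (1.2 equiv), 0 °C → rt
Reagents that add atoms: p-toluenesulfonyl chloride Cc1ccc(S(=O)(=O)Cl)cc1
Why: N-sulfonylation of the sodium indolide, which works because the 3-formyl group makes N–H acidic and the anion reacts with TsCl at nitrogen, while the non-enolisable aldehyde, the aryl bromide and the methyl ether are inert to NaH at 0 °C.

Step 3
Reactants: 4 6-bromo-4-methoxy-1-tosyl-1H-indole-3-carbaldehyde; 5 tosylmethyl isocyanide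
Product: 7 5-(6-bromo-4-methoxy-1-tosyl-1H-indol-3-yl)oxazole, via trans-4-tosyloxazoline 6 (not isolated)
Conditions: 5 (1.2 equiv), DBU (2.5 equiv), dry DME, rt then 70 °C
Reagents that add atoms: tosylmethyl isocyanide (5) Cc1ccc(S(=O)(=O)C[N+]#[C-])cc1
Why: DBU deprotonates the CH2 of 5, which lies between sulfonyl and isocyano groups, and the carbanion adds to the formyl carbon of 4 to make the C4–C5 bond. The resulting alkoxide attacks the terminal isocyanide carbon in a 5-endo-dig closure that makes O1–C2, and protonation at C2 by protonated DBU gives oxazoline 6. Base-induced loss of p-toluenesulfinate across C4–C5 then aromatises the ring to 7 and removes both transient stereocentres, so no stereocontrol is needed. This is the van Leusen oxazole synthesis, a standard reaction of aromatic and heteroaromatic aldehydes. Regiochemistry is built into the reagent pair, because the carbonyl carbon must become C5 and the isocyanide supplies C4–H, N3 and C2–H in that order. The selectivity required is carbonyl addition over N–S cleavage: the N1 sulfonyl group draws the nitrogen lone pair out of the N1–C2=C3–CHO push-pull system, which keeps the aldehyde electrophilic next to the peri 4-methoxy group, and a non-nucleophilic amidine base in an aprotic ether (in place of carbonate in methanol) keeps that sulfonamide in place.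

Step 4
Reactants: 7 5-(6-bromo-4-methoxy-1-tosyl-1H-indol-3-yl)oxazole
Product: 10 5-(6-bromo-4-methoxy-1-tosyl-1H-indol-3-yl)-2,4-diiodooxazole, via lithium isocyanoenolate 8 (not isolated), via 4-iodooxazole 9 (not isolated)
Conditions: LiN(SiMe3)2 (1.3 equiv), THF/DMPU, −78 °C; I2 (1.3 equiv); then LiN(SiMe3)2 (1.5 equiv), −78 °C; I2 (1.5 equiv), −78 → 0 °C; aq Na2S2O3
Reagents that add atoms: iodine II
Why: LiN(SiMe3)2 removes only the most acidic proton, oxazole C2–H, and in the presence of DMPU the 2-lithiooxazole reacts through its ring-opened valence tautomer 8, whose enolate carbon is iodinated and recloses to 9 (the known C4 iodination of 5-substituted oxazoles by way of 2-lithiooxazoles), after which a second C2 deprotonation and iodination gives 10, the amide base being too weak to metalate indole C2–H and unable to exchange with C6–Br.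

Step 5
Reactants: 10 5-(6-bromo-4-methoxy-1-tosyl-1H-indol-3-yl)-2,4-diiodooxazole; 11 (1-(tert-butoxycarbonyl)-1H-pyrrol-2-yl)boronic acid
Product: 12 tert-butyl 2-[5-(6-bromo-4-methoxy-1-tosyl-1H-indol-3-yl)-4-iodooxazol-2-yl]-1H-pyrrole-1-carboxylate
Conditions: 11 (1.15 equiv), Pd(PPh3)4 (5 mol %), 2 M aq Na2CO3, DME, 60–65 °C
Reagents that add atoms: (1-(tert-butoxycarbonyl)-1H-pyrrol-2-yl)boronic acid (11) CC(C)(C)OC(=O)n1cccc1B(O)O
Why: Suzuki–Miyaura coupling in which zerovalent palladium inserts fastest into C2–I, the unhindered and most electron-poor carbon between O1 and N3, whereas C4–I is shielded by the neighbouring 4-methoxyindolyl group and C6–Br is an intrinsically slower aryl bromide, so near-stoichiometric boronic acid at moderate temperature should stop at monocoupling.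

Step 6
Reactants: 12 tert-butyl 2-[5-(6-bromo-4-methoxy-1-tosyl-1H-indol-3-yl)-4-iodooxazol-2-yl]-1H-pyrrole-1-carboxylate
Product: 13 5-(6-bromo-4-methoxy-1H-indol-3-yl)-4-iodo-2-(1H-pyrrol-2-yl)oxazole (target)
Conditions: 2 M aq NaOH (6 equiv), 1,4-dioxane, 60 °C; neutral work-up
Reagents that add atoms: none
Why: Alkaline hydrolysis, in which hydroxide attacks the sulfonyl sulfur (the indolide is a good leaving group thanks to the 3-oxazolyl and 6-bromo substituents) and the pyrrole carbamate carbonyl (pyrrolide leaving group), so both N-protecting groups fall in one operation, while the absence of acid avoids protodeiodination at oxazole C4, the absence of reducing metals spares C–I and C–Br, and the absence of an alcohol cosolvent avoids an alkyl tosylate that could N-alkylate the product.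

Compound list
1 | 6-bromo-4-methoxy-1H-indole | COc1cc(Br)cc2[nH]ccc12 | starting material
2 | [(6-bromo-4-methoxy-1H-indol-3-yl)methylidene]dimethylammonium chloride | COc1cc(Br)cc2[nH]cc(C=[N+](C)C)c12.[Cl-] | intermediate (not isolated)
3 | 6-bromo-4-methoxy-1H-indole-3-carbaldehyde | COc1cc(Br)cc2[nH]cc(C=O)c12 | intermediate
4 | 6-bromo-4-methoxy-1-tosyl-1H-indole-3-carbaldehyde | COc1cc(Br)cc2n(S(=O)(=O)c3ccc(C)cc3)cc(C=O)c12 | intermediate
5 | tosylmethyl isocyanide | Cc1ccc(S(=O)(=O)C[N+]#[C-])cc1 | starting material
6 | trans-5-(6-bromo-4-methoxy-1-tosyl-1H-indol-3-yl)-4-tosyl-4,5-dihydrooxazole (racemic, one enantiomer drawn) | COc1cc(Br)cc2n(S(=O)(=O)c3ccc(C)cc3)cc([C@H]4OC=N[C@@H]4S(=O)(=O)c5ccc(C)cc5)c12 | intermediate (not isolated)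
7 | 5-(6-bromo-4-methoxy-1-tosyl-1H-indol-3-yl)oxazole | COc1cc(Br)cc2n(S(=O)(=O)c3ccc(C)cc3)cc(-c3cnco3)c12 | intermediate
8 | lithium (Z)-1-(6-bromo-4-methoxy-1-tosyl-1H-indol-3-yl)-2-isocyanoethen-1-olate | COc1cc(Br)cc2n(S(=O)(=O)c3ccc(C)cc3)cc(/C([O-])=C/[N+]#[C-])c12.[Li+] | intermediate (not isolated)
9 | 5-(6-bromo-4-methoxy-1-tosyl-1H-indol-3-yl)-4-iodooxazole | COc1cc(Br)cc2n(S(=O)(=O)c3ccc(C)cc3)cc(-c3ocnc3I)c12 | intermediate (not isolated)
10 | 5-(6-bromo-4-methoxy-1-tosyl-1H-indol-3-yl)-2,4-diiodooxazole | COc1cc(Br)cc2n(S(=O)(=O)c3ccc(C)cc3)cc(-c3oc(I)nc3I)c12 | intermediate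
11 | (1-(tert-butoxycarbonyl)-1H-pyrrol-2-yl)boronic acid | CC(C)(C)OC(=O)n1cccc1B(O)O | starting material
12 | tert-butyl 2-[5-(6-bromo-4-methoxy-1-tosyl-1H-indol-3-yl)-4-iodooxazol-2-yl]-1H-pyrrole-1-carboxylate | COc1cc(Br)cc2n(S(=O)(=O)c3ccc(C)cc3)cc(-c3oc(-c4cccn4C(=O)OC(C)(C)C)nc3I)c12 | intermediate
13 | 5-(6-bromo-4-methoxy-1H-indol-3-yl)-4-iodo-2-(1H-pyrrol-2-yl)oxazole | COc1cc(Br)cc2[nH]cc(-c3oc(-c4ccc[nH]4)nc3I)c12 | target

Total step count: 6
Longest linear sequence: 6 steps (1 → 13)

Steps most likely to fail

Step 3. Carbonyl addition may be slow at the formyl group crowded by the peri methoxy group. The N-sulfonyl group may be lost early, which would restore the unreactive vinylogous amide. The sequence may also stall before sulfinate elimination. The fallback sets out from 1 and comes back at 7, and it makes the indole C3–oxazole C5 bond by cross-coupling instead of ring construction. Compound 1 is iodinated at C3 (I2, KOH, DMF) to 6-bromo-3-iodo-4-methoxy-1H-indole F1. This is tosylated at once (NaH, TsCl, THF) to 6-bromo-3-iodo-4-methoxy-1-tosyl-1H-indole F2. Selective coupling at C3–I follows, using commercial 2-(triisopropylsilyl)oxazol-5-ylboronic acid pinacol ester (CC(C)[Si](C(C)C)(C(C)C)c1ncc(B2OC(C)(C)C(C)(C)O2)o1) with Pd(PPh3)4, aq Na2CO3 and DME at 70 °C. This gives 5-(6-bromo-4-methoxy-1-tosyl-1H-indol-3-yl)-2-(triisopropylsilyl)oxazole F3. The labile C2 silyl group is then removed (TBAF, THF, 0 °C) to give 7.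

Step 4. The lithiated oxazole may partition between C2 and C4 attack, the amide base may be consumed by iodine, and the second cycle may be incomplete, so that mono-iodides persist. The fallback sets out from 7 and comes back at 10, and it makes the C4–I bond by electrophilic substitution instead of anion chemistry. NIS in DMF at rt iodinates oxazole C4, the β-carbon of the O1–C5=C4 enol ether and the most electron-rich position left in the N-tosylated system, and 9 is now isolated. A single C2 deprotonation in pure THF (LiN(SiMe3)2, −78 °C, then I2) then gives 10.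

Step 5. Protodeboronation of the 2-pyrrolylboronic acid may outrun transmetalation. A second oxidative addition at C4–I or C6–Br, or hydrodeiodination, may occur once more boronic acid and heat are applied. The fallback sets out from 10 and comes back at 12. It is a base-free Stille coupling with commercial tert-butyl 2-(tributylstannyl)-1H-pyrrole-1-carboxylate (CCCC[Sn](CCCC)(CCCC)c1cccn1C(=O)OC(C)(C)C). One equivalent is used with Pd(PPh3)4 and CuI in DMF at 50 °C. The stannane does not protodemetalate, so exactly one equivalent can be dosed and the coupling can be held at C2.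

Further compounds
F1 | step 3 | 6-bromo-3-iodo-4-methoxy-1H-indole | COc1cc(Br)cc2[nH]cc(I)c12
F2 | step 3 | 6-bromo-3-iodo-4-methoxy-1-tosyl-1H-indole | COc1cc(Br)cc2n(S(=O)(=O)c3ccc(C)cc3)cc(I)c12
F3 | step 3 | 5-(6-bromo-4-methoxy-1-tosyl-1H-indol-3-yl)-2-(triisopropylsilyl)oxazole | COc1cc(Br)cc2n(S(=O)(=O)c3ccc(C)cc3)cc(-c3cnc([Si](C(C)C)(C(C)C)C(C)C)o3)c12
F0 | step 4 | none | none
F0 | step 5 | none | none
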